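The tetralin is numbered so that C1 bears the pendant guaiacyl ring, C2 the CH2OSO3H arm and C3 the CH2OH arm. C8a is the fusion carbon next to C1, para to OMe. The route rests on cutting C2–C3 and C1–C8a of the carbocycle. C2 is a styrene β-carbon and C3 a malonate carbon, both donors, so oxidation must join them. C1, benzylic to a para-oxygenated ring, then becomes a cation that the second arene captures at C8a. One manganese-mediated electrolysis thus converts an acyclic mixed malonate (8-phenylmenthyl ester, O-benzylconiferyl ester, 4-benzyloxy-3-methoxybenzyl substituent) into the lactone-fused aryltetralin: two rings, two C–C bonds, three stereocentres. The lactone keeps both CH2O arms distinct for the later sulfation.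

Key step: step 6

Remarks before the steps
- Stereochemical bookkeeping: the target is (1S,2R,3R), with C1-aryl/C2-arm trans and C2-arm/C3-arm trans. The same three descriptors apply to 12, 15 and 17–24. In 12 the auxiliary ester stands where CH2OH will be, and the lactone C=O is cis to the C2 arm.
- Assumption (sense of induction): the route is written for the auxiliary enantiomer that gives the (1S,2R,3R) lactone 12, and facial control is expected from a model in which the ester C=O eclipses the carbinol C–H, the cumyl phenyl covers one radical face, and the cyclising ester lies syn to the auxiliary carbonyl. Both enantiomers of 8-phenylmenthol are commercial.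
- Assumption (protonation state): the target is drawn as the hydrogen sulfate, so the last step ends with protonation of the sodium salt 23, which is the storable form.

Step 1
Reactants: 1 ferulic acid
Product: 2 benzyl (E)-3-(4-benzyloxy-3-methoxyphenyl)acrylate
Conditions: BnBr (2.3 equiv), K2CO3, DMF, 60 °C
Reagents that add atoms: benzyl bromide, BrCc1ccccc1
Why: Williamson-type double O-alkylation, in which carbonate deprotonates both the phenol and the acid and both anions are benzylated by SN2, masks the phenol and gives a reducible ester in one operation.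

Step 2
Reactants: 2 benzyl (E)-3-(4-benzyloxy-3-methoxyphenyl)acrylate
Product: 3 (E)-O-benzylconiferyl alcohol
Conditions: DIBAL-H (2.5 equiv), CH2Cl2, −78 to 0 °C; Rochelle salt
Reagents that add atoms: none
Why: DIBAL-H 1,2-reduction of a cinnamate ester stops at the allylic alcohol and leaves the E-alkene and the aryl benzyl ether untouched.

Step 3
Reactants: 4 O-benzylvanillin; 5 Meldrum's acid
Product: 7 5-(4-benzyloxy-3-methoxybenzyl) Meldrum's acid, via benzylidene Meldrum's acid 6 (not isolated)
Conditions: L-proline (20 mol %), Hantzsch ester (1.05 equiv), EtOH, 25 °C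
Reagents that add atoms: none
Why: Knoevenagel condensation followed in the same flask by Hantzsch-ester transfer hydrogenation of the strongly electrophilic alkylidene (three-component reductive alkylation) gives the mono-benzylated Meldrum's acid without dialkylation.

Step 4
Reactants: 7 5-(4-benzyloxy-3-methoxybenzyl) Meldrum's acid; 8 8-phenylmenthol of the appropriate hand
Product: 9 8-phenylmenthyl hydrogen (4-benzyloxy-3-methoxybenzyl)malonate
Conditions: PhMe, 100 °C
Reagents that add atoms: none
Why: Thermal alcoholysis of a Meldrum's acid (ring opening with loss of acetone) accepts hindered secondary alcohols and stops at the malonic half-ester below its decarboxylation temperature; the new malonate stereocentre forms as a labile mixture that step 6 erases.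

Step 5
Reactants: 9 8-phenylmenthyl hydrogen (4-benzyloxy-3-methoxybenzyl)malonate; 3 (E)-O-benzylconiferyl alcohol
Product: 10 8-phenylmenthyl O-benzylconiferyl (4-benzyloxy-3-methoxybenzyl)malonate
Conditions: DCC, DMAP (10 mol %), CH2Cl2, 0 to 25 °C
Reagents that add atoms: none
Why: Steglich esterification couples the half-acid with the acid-sensitive allylic alcohol under neutral conditions at the acyl carbon, so neither allylic transposition nor E/Z isomerisation is expected.

Step 6
Reactants: 10 8-phenylmenthyl O-benzylconiferyl (4-benzyloxy-3-methoxybenzyl)malonate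
Product: 12 cis-fused (1S,2R,3R)-aryltetralin lactone bearing the 8-phenylmenthyl ester on C3, via lactone benzylic cation 11 (not isolated)
Conditions: Mn(OAc)2·4H2O (30 mol %), KOAc (0.5 M), AcOH/EtOAc 4:1, 55 °C; glass-frit divided cell, graphite-felt anode, Pt cathode, 2 mA cm−2, 2.2–2.5 F mol−1; 10 added by syringe pump during the run
Reagents that add atoms: none
Why: Mn(III) acetate, renewed at the anode, oxidises the chelated manganese enolate of 10 to the electrophilic C3 malonyl radical, which adds to the electron-rich styrene at C2; the C1 benzylic radical, made easy to oxidise by its para-benzyloxy group, gives up a second electron to form cation 11, the benzyl arm on C3 attacks it through C8a with loss of a proton, and the two protons are reduced to hydrogen at the cathode. The closest known reaction types are the Mn(III)-promoted annulation of benzylmalonates with alkenes to tetralins, the Mn(III) lactonising cyclisation of cinnamyl malonates and acetoacetates, Mn(III) cyclisations steered by 8-phenylmenthyl esters, and electrolyses run with catalytic Mn(II)/Mn(III) acetate. The γ-lactone closes by a radical 5-exo-trig addition, and the carbocycle closes by a cationic six-membered Friedel–Crafts alkylation that is 6-endo with respect to the arene C4a–C8a bond. C3 is set by the auxiliary, whose cumyl phenyl stacks over one face of the planar radical while the cyclising ester, which must twist out of plane, sits syn to the auxiliary carbonyl and clear of that phenyl, so the alkene arrives from the open face; C2 follows from C3 because the bulky auxiliary ester goes anti to the C1 carbon in the 5-exo transition state and only the adduct with benzyl arm and C1 cis on the lactone can reach the cation (cis fusion); C1 is set in the second closure, where the aryl group takes the pseudo-equatorial position trans to the C2–CH2O bond. The step needs oxidation of Mn(II) at the anode in preference to the styrene and the dialkoxyarenes, which a high Mn(II)-to-substrate ratio at the electrode secures (slow addition, low current density, divided cell), and it needs closure at C8a and not at the carbon flanked by CH2 and OMe, which the para-directing methoxy group and the crowding of the other site secure. Slow addition also keeps 10 dilute so that cyclisation can outrun intermolecular addition despite the unfavourable ester rotamer population, and any acetate adduct at C1 can re-ionise in warm acetic acid and drain to 12.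

Step 7
Reactants: 12 cis-fused (1S,2R,3R)-aryltetralin lactone bearing the 8-phenylmenthyl ester on C3
Product: 15 C2-arm TBS ether malonic half-acid, via potassium hydroxy-carboxylate 13 (not isolated), via bis-silyl derivative 14 (not isolated)
Conditions: KOH (1.1 equiv), THF/MeOH/H2O, 25 °C, evaporate, PhMe azeotrope; TBSCl (3 equiv), imidazole, DMF, 25 °C; K2CO3, MeOH/THF/H2O, 0 °C; KHSO4 to pH 4, 0 °C
Reagents that add atoms: potassium hydroxide, [K+].[OH-]; tert-butyldimethylsilyl chloride, CC(C)(C)[Si](C)(C)Cl
Why: Saponification attacks the exposed γ-lactone and not the shielded 8-phenylmenthyl ester, and because the free γ-hydroxy acid would close again on acidification the salt is bis-silylated first and only the labile silyl ester is then cleaved (the standard lactone to silyloxy-acid sequence), with no stereocentre touched.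

Step 8
Reactants: 15 C2-arm TBS ether malonic half-acid
Product: 17 (1S,2R,3R)-trans 8-phenylmenthyl ester, via C3-epimeric esters 16 (not isolated)
Conditions: Et3N (1 equiv), DMF, 120 °C; concentrate; t-BuOK (0.3 equiv), THF/t-BuOH, 25 °C; AcOH quench
Reagents that add atoms: none
Why: Thermal decarboxylation of the malonic half-acid through the ester enol removes the former lactone carbon, and alkoxide-catalysed enolisation then equilibrates C3 to the all-equatorial 1,2-trans-2,3-trans ester, which is safe only because the silyl ether stops the C2-arm oxygen from lactonising onto the ester (a fused lactone would tend toward the cis, wrong C3 epimer).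

Step 9
Reactants: 17 (1S,2R,3R)-trans 8-phenylmenthyl ester
Product: 18 C3-arm alcohol C2-arm TBS ether
Conditions: DIBAL-H (3 equiv), CH2Cl2, −78 to 0 °C; Rochelle salt
Reagents that add atoms: none
Why: DIBAL-H ester reduction gives the C3 hydroxymethyl arm and releases the auxiliary for recovery, fixes C3 (no longer enolisable), and its weakly basic aluminium alkoxides avoid cleavage or migration of the silyl group.

Step 10
Reactants: 18 C3-arm alcohol C2-arm TBS ether
Product: 19 C3-arm benzyl carbonate C2-arm TBS ether
Conditions: CbzCl (1.5 equiv), pyridine, DMAP (10 mol %), CH2Cl2, 0 °C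
Reagents that add atoms: benzyl chloroformate, O=C(Cl)OCc1ccccc1
Why: Amine-mediated acylation with a chloroformate blocks the only free hydroxyl without forming an alkoxide, so the silyl group cannot wander between the 1,4-related oxygens, and the carbonate is chosen because it falls in the final hydrogenolysis.

Step 11
Reactants: 19 C3-arm benzyl carbonate C2-arm TBS ether
Product: 20 C2-arm alcohol C3-arm benzyl carbonate
Conditions: HF·pyridine, THF/pyridine, 0 to 25 °C
Reagents that add atoms: none
Why: Fluoride desilylation in a buffered acidic medium frees the C2-arm alcohol without an alkoxide stage, so the neighbouring carbonate neither migrates nor cyclises, and benzyl ethers are inert.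

Step 12
Reactants: 20 C2-arm alcohol C3-arm benzyl carbonate
Product: 22 sodium C2-arm sulfate, via pyridinium sulfate 21 (not isolated)
Conditions: SO3·pyridine (5 equiv), pyridine, 25 °C; aq NaHCO3
Reagents that add atoms: sulfur trioxide–pyridine complex, O=S(=O)([O-])[n+]1ccccc1; sodium hydrogencarbonate, [Na+].OC([O-])=O
Why: O-sulfation with an amine–SO3 complex can only take place at the single free hydroxyl, the C2 arm, and cation exchange with hydrogencarbonate gives the robust, chromatographable sodium monoester.

Step 13
Reactants: 22 sodium C2-arm sulfate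
Product: 24 target hydrogen sulfate CNP0184747.1, via sodium salt of the target 23 (not isolated)
Conditions: H2 (1 atm), 10% Pd/C, MeOH, 25 °C; filter; HCl (1.0 equiv), H2O, 0 °C; C18 desalting, freeze-drying
Reagents that add atoms: none
Why: Catalytic hydrogenolysis cleaves both aryl benzyl ethers and the benzyl carbonate (which then loses CO2) under neutral conditions that leave the alkyl sulfate salt, the diaryl methine and all three stereocentres untouched, and one equivalent of cold mineral acid delivers the protonated form.

Compound list
1 | ferulic acid | COc1cc(/C=C/C(=O)O)ccc1O | starting material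
2 | benzyl (E)-3-(4-benzyloxy-3-methoxyphenyl)acrylate | COc1cc(/C=C/C(=O)OCc2ccccc2)ccc1OCc1ccccc1 | intermediate
3 | (E)-3-(4-benzyloxy-3-methoxyphenyl)prop-2-en-1-ol (O-benzylconiferyl alcohol) | COc1cc(/C=C/CO)ccc1OCc1ccccc1 | intermediate
4 | 4-benzyloxy-3-methoxybenzaldehyde (O-benzylvanillin) | COc1cc(C=O)ccc1OCc1ccccc1 | starting material
5 | Meldrum's acid | CC1(C)OC(=O)CC(=O)O1 | starting material
6 | 5-(4-benzyloxy-3-methoxybenzylidene) Meldrum's acid | COc1cc(C=C2C(=O)OC(C)(C)OC2=O)ccc1OCc1ccccc1 | intermediate
7 | 5-(4-benzyloxy-3-methoxybenzyl) Meldrum's acid | COc1cc(CC2C(=O)OC(C)(C)OC2=O)ccc1OCc1ccccc1 | intermediate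
8 | 8-phenylmenthol (one enantiomer; the SMILES omit its stereocentres, here and in its esters) | OC1CC(C)CCC1C(C)(C)c1ccccc1 | starting material
9 | 8-phenylmenthyl hydrogen 2-(4-benzyloxy-3-methoxybenzyl)malonate, both epimers at the malonate carbon | COc1cc(CC(C(=O)O)C(=O)OC2CC(C)CCC2C(C)(C)c2ccccc2)ccc1OCc1ccccc1 | intermediate
10 | 8-phenylmenthyl (E)-3-(4-benzyloxy-3-methoxyphenyl)allyl 2-(4-benzyloxy-3-methoxybenzyl)malonate, both epimers at the malonate carbon | COc1cc(/C=C/COC(=O)C(Cc2ccc(OCc3ccccc3)c(OC)c2)C(=O)OC2CC(C)CCC2C(C)(C)c2ccccc2)ccc1OCc1ccccc1 | intermediate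
11 | γ-lactone with the C1 benzylic cation; benzyl arm on C3 and cationic carbon on C2 cis on the lactone, auxiliary ester on C3 | COc1cc([CH+][C@H]2COC(=O)[C@]2(Cc2ccc(OCc3ccccc3)c(OC)c2)C(=O)OC2CC(C)CCC2C(C)(C)c2ccccc2)ccc1OCc1ccccc1 | intermediate
12 | (1S,2R,3R) cis-fused aryltetralin γ-lactone: lactone C=O and 8-phenylmenthyl ester on C3, lactone CH2O on C2, 4-benzyloxy-3-methoxyphenyl on C1 trans to C2–CH2O, 7-OBn, 6-OMe | COc1cc([C@H]2c3cc(OCc4ccccc4)c(OC)cc3C[C@@]4(C(=O)OC5CC(C)CCC5C(C)(C)c5ccccc5)[C@@H]2COC4=O)ccc1OCc1ccccc1 | intermediate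
13 | potassium salt of the ring-opened hydroxy acid (C2–CH2OH, C3–CO2K, C3–CO2-phenylmenthyl) | COc1cc([C@H]2c3cc(OCc4ccccc4)c(OC)cc3C[C@@](C(=O)[O-])(C(=O)OC4CC(C)CCC4C(C)(C)c4ccccc4)[C@@H]2CO)ccc1OCc1ccccc1.[K+] | intermediate
14 | TBS ether TBS ester of the hydroxy acid | COc1cc([C@H]2c3cc(OCc4ccccc4)c(OC)cc3C[C@@](C(=O)O[Si](C)(C)C(C)(C)C)(C(=O)OC4CC(C)CCC4C(C)(C)c4ccccc4)[C@@H]2CO[Si](C)(C)C(C)(C)C)ccc1OCc1ccccc1 | intermediate
15 | (1S,2R,3R) malonic half-acid: C3–CO2H, C3–CO2-phenylmenthyl, C2–CH2OTBS | COc1cc([C@H]2c3cc(OCc4ccccc4)c(OC)cc3C[C@@](C(=O)O)(C(=O)OC4CC(C)CCC4C(C)(C)c4ccccc4)[C@@H]2CO[Si](C)(C)C(C)(C)C)ccc1OCc1ccccc1 | intermediate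
16 | decarboxylated 8-phenylmenthyl ester, (1S,2R), both epimers at C3 | COc1cc([C@H]2c3cc(OCc4ccccc4)c(OC)cc3CC(C(=O)OC4CC(C)CCC4C(C)(C)c4ccccc4)[C@@H]2CO[Si](C)(C)C(C)(C)C)ccc1OCc1ccccc1 | intermediate
17 | (1S,2R,3R) all-trans 8-phenylmenthyl ester, C2–CH2OTBS | COc1cc([C@H]2c3cc(OCc4ccccc4)c(OC)cc3C[C@@H](C(=O)OC4CC(C)CCC4C(C)(C)c4ccccc4)[C@@H]2CO[Si](C)(C)C(C)(C)C)ccc1OCc1ccccc1 | intermediate
18 | (1S,2R,3R) di-O-benzylisolariciresinol C2-arm TBS ether (C3–CH2OH free) | COc1cc([C@H]2c3cc(OCc4ccccc4)c(OC)cc3C[C@@H](CO)[C@@H]2CO[Si](C)(C)C(C)(C)C)ccc1OCc1ccccc1 | intermediate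
19 | (1S,2R,3R) C3-arm benzyl carbonate, C2-arm TBS ether | COc1cc([C@H]2c3cc(OCc4ccccc4)c(OC)cc3C[C@@H](COC(=O)OCc4ccccc4)[C@@H]2CO[Si](C)(C)C(C)(C)C)ccc1OCc1ccccc1 | intermediate
20 | (1S,2R,3R) C3-arm benzyl carbonate, C2–CH2OH free | COc1cc([C@H]2c3cc(OCc4ccccc4)c(OC)cc3C[C@@H](COC(=O)OCc4ccccc4)[C@@H]2CO)ccc1OCc1ccccc1 | intermediate
21 | pyridinium salt of the protected C2-arm sulfate | COc1cc([C@H]2c3cc(OCc4ccccc4)c(OC)cc3C[C@@H](COC(=O)OCc4ccccc4)[C@@H]2COS(=O)(=O)[O-])ccc1OCc1ccccc1.c1cc[nH+]cc1 | intermediate
22 | sodium salt of the protected C2-arm sulfate | COc1cc([C@H]2c3cc(OCc4ccccc4)c(OC)cc3C[C@@H](COC(=O)OCc4ccccc4)[C@@H]2COS(=O)(=O)[O-])ccc1OCc1ccccc1.[Na+] | intermediate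
23 | sodium salt of the target | COc1cc([C@H]2c3cc(O)c(OC)cc3C[C@@H](CO)[C@@H]2COS(=O)(=O)[O-])ccc1O.[Na+] | intermediate
24 | CNP0184747.1, (1S,2R,3R)-isolariciresinol C2-arm hydrogen sulfate | COc1cc([C@H]2c3cc(O)c(OC)cc3C[C@@H](CO)[C@@H]2COS(=O)(=O)O)ccc1O | target

Total step count: 13
Longest linear sequence: 11 (steps 3–13 from 4; the branch from 1 through steps 1, 2 and 5–13 is equally long)

Steps most likely to fail

Step 6. What may go wrong:
- weak facial discrimination at the malonyl radical;
- direct anodic oxidation of the styrene or the dialkoxyarenes;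
- intermolecular radical addition;
- capture of the C1 cation by acetate or by the auxiliary carbonyl.

The fallback generates the radical reductively, without electrode or metal oxidant. Setting out from 10, soft enolisation with bromine transfer (DBU, CBrCl3, CH2Cl2, 0 °C) should give the α-bromomalonate F1. Visible-light photoredox catalysis follows (fac-Ir(ppy)3, 2,6-lutidine, MeCN, blue light, 0–25 °C, optionally Mg(ClO4)2 to hold the two carbonyls syn). It reduces the C–Br bond to the same C3 radical. The oxidised photocatalyst then takes the C1 radical to cation 11, and Friedel–Crafts closure comes back to the route at 12.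

Step 7. What may go wrong: sluggish hydroxide attack at a carbonyl next to a quaternary carbon, or reclosure of the lactone while the hydroxy-carboxylate is dried and silylated.

The fallback removes the surplus carbon as formate and not as CO2. Setting out from 12, DIBAL-H (1 equiv, CH2Cl2, −78 °C) should reduce only the lactone to the lactol F2. K2CO3 in MeOH at 0 °C then triggers retro-Claisen deformylation of its non-enolisable α-formyl ester tautomer, giving the C3-epimeric hydroxy esters F3. Immediate silylation (TBSCl, imidazole, DMF) comes back to the route at 16.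

Step 8. What may go wrong: slow enolisation of the shielded ester or an insufficient bias in the equilibrium, so that C3 stays mixed.

The fallback equilibrates at the aldehyde oxidation level, where enolisation is easy and the auxiliary is gone. Setting out from 16, DIBAL-H reduction should give the C3-epimeric alcohols F4. Dess–Martin oxidation then gives the C3-epimeric aldehydes F5, and DBU in CH2Cl2 converts these into the equatorial trans aldehyde F6. NaBH4 in MeOH comes back to the route at 18.

Further compounds
F1 | step 6 | 8-phenylmenthyl O-benzylconiferyl 2-bromo-2-(4-benzyloxy-3-methoxybenzyl)malonate, both epimers at the malonate carbon | COc1cc(/C=C/COC(=O)C(Br)(Cc2ccc(OCc3ccccc3)c(OC)c2)C(=O)OC2CC(C)CCC2C(C)(C)c2ccccc2)ccc1OCc1ccccc1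
F2 | step 7 | lactol of 12, both anomers | COc1cc([C@H]2c3cc(OCc4ccccc4)c(OC)cc3C[C@@]4(C(=O)OC5CC(C)CCC5C(C)(C)c5ccccc5)[C@@H]2COC4O)ccc1OCc1ccccc1
F3 | step 7 | (1S,2R) hydroxy 8-phenylmenthyl ester, both epimers at C3 | COc1cc([C@H]2c3cc(OCc4ccccc4)c(OC)cc3CC(C(=O)OC4CC(C)CCC4C(C)(C)c4ccccc4)[C@@H]2CO)ccc1OCc1ccccc1
F4 | step 8 | (1S,2R) C3-arm alcohol C2-arm TBS ether, both epimers at C3 | COc1cc([C@H]2c3cc(OCc4ccccc4)c(OC)cc3CC(CO)[C@@H]2CO[Si](C)(C)C(C)(C)C)ccc1OCc1ccccc1
F5 | step 8 | (1S,2R) C3 aldehyde C2-arm TBS ether, both epimers at C3 | COc1cc([C@H]2c3cc(OCc4ccccc4)c(OC)cc3CC(C=O)[C@@H]2CO[Si](C)(C)C(C)(C)C)ccc1OCc1ccccc1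
F6 | step 8 | (1S,2R,3R) trans C3 aldehyde C2-arm TBS ether | COc1cc([C@H]2c3cc(OCc4ccccc4)c(OC)cc3C[C@@H](C=O)[C@@H]2CO[Si](C)(C)C(C)(C)C)ccc1OCc1ccccc1
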